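**Design of a synthesis of CNP0107492.1 (compound 20) by ester Wittig closure of the flavone ring**

## The problem

Target 20 is a biflavonoid in which two C15 units share one biaryl bond. A (2S)-5-hydroxy-7-methoxyflavanone (ring A fused to the dihydropyranone ring C, ring B on C2) is joined from C3' of ring B to C8'' of a 5'',7'',4'''-trihydroxyflavone (ring D fused to pyranone ring F, ring E on C2''). The C3'–C8'' bond has three ortho substituents (the C4' oxygen, O1'' via C8a'', the C7'' oxygen) and must sit on C8'', not on the electronically equivalent C6''. Flavones of this oxygenation pattern can drift from the 8-aryl to the 6-aryl series when ring F is opened and reclosed under acid (Wessely–Moser), so ring F has to be closed where that channel does not exist. C2 is the only stereocentre and nothing else in the molecule can direct it. It is also fragile: it is benzylic, β to the C4 ketone and para to the C4' oxygen, so base or hot acid opens ring C to the chalcone and returns racemate. It must therefore be set by a catalyst, late, and be followed only by neutral chemistry. Five phenols are free and the C7 oxygen alone is a methyl ether, so the protecting groups must leave under conditions that spare an aryl methyl ether, the C2''=C3'' enol ether and C2. The enabling feature lies in ring D: the C8a'' oxygen is ortho to C4a'', which carries the C4'' carbonyl. An aroyl ester on that oxygen and a phosphorus ylide on C3'' therefore face each other and can be joined as the C2''=C3'' double bond, closing ring F thermally without acid, base or a free 1,3-diketone.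

## Retrosynthesis

**20 ⇒ 19.** Only O–benzyl bonds are cut. All five phenols are carried as benzyl ethers because these survive every earlier step (carbonate, palladium coupling, silyl triflate, phosphine, 110 °C) and are cleaved by hydrogenolysis under neutral conditions. The alternative, methyl ethers, would force a late demethylation that must distinguish five methyl ethers from the C7 methoxy group. The forward reaction only has to leave the C2–O1 benzylic bond and the flavone double bond alone.

**19 ⇒ 14 + 18.** The C2–C1' bond is cut, which divides the molecule into the whole flavone half with ring B (boronic acid 14) and a small ring A chromone (18). The neighbouring cuts are O1–C2 (chalcone cyclisation) and C4–C4a (acylation). Both need several steps on the large fragment and set C2 less reliably or expose it to acid. The chosen cut creates C2 in a single catalytic step in a weakly acidic medium. It asks for enantioface control by a chiral palladium catalyst, and for reaction at the unsubstituted C2=C3 of 18 in preference to the aryl-substituted C2''=C3'' of 14.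

**14 ⇒ 13 ⇒ 12.** The C1'–B bond is traced back through pinacol boronate 13 to the C1'–Cl bond of 12. Chlorine is the one ring B substituent that is inert while the biaryl bond is made from an iodide, and it can still be activated later by a bulky phosphine. Carrying boron itself through the sequence would not survive the coupling, halogenation and ylide steps. The forward steps are a chloride borylation and a mild ester hydrolysis.

**12 ⇒ 11 (key disconnection).** The C2''=C3'' double bond of ring F is cut, which gives phosphorane 11, with the ylide on the C4'' acyl group and the ring E acid as an ester on the C8a'' oxygen. Against an acid-mediated dehydration of a 1,3-diketone this closure is neutral and irreversible through loss of the phosphine oxide. Against a chalcone oxidation it needs no oxidant near the benzyl ethers. The position of the ester decides the regiochemistry outright. The precursor is an open-chain ester, and the forward reaction only needs heat.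

**11 ⇒ 9 + 10, 9 ⇒ 7 ⇒ 5.** The ester C–O bond is cut to the hydroxy ylide 9 and acid chloride 10. The C8a'' hydroxyl is the only free oxygen in 9. The C3''–P bond leads back through phosphonium salt 8 to bromoketone 7, and the C–Br bond to methyl ketone 5 via its silyl enol ether 6. The alternative order (ester first, halogen second) is kept in reserve. Bromination via the enol ether is chosen because ring D has a very electron-rich free carbon (C6'') that would compete for any free electrophilic bromine.

**5 ⇒ 3 + 4, 3 ⇒ 2 ⇒ 1.** The C3'–C8'' biaryl bond is cut to iodide 3 and boronic acid 4, which is bought with the chlorine and the benzyl ether in place. The iodide comes from 2 by iodination ortho to the only free hydroxyl, and 2 from triol 1 by a double benzylation that leaves the chelated hydroxyl untouched. The same hydroxyl thus directs the iodine, becomes O1'', and fixes the aryl group on C8''. Making the biaryl bond at the acetophenone stage, not on a finished flavone, keeps the hindered coupling on a small, soluble substrate.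

**18 ⇒ 16 ⇒ 15.** The O1–C2 and C2–C3 bonds of the ring A chromone are cut to acetophenone 16 plus a one-carbon unit (through enaminone 17). 16 comes from 15 by monobenzylation, which masks the C5 oxygen with the same group as the others so that one final step frees all of them.

## Roads not taken

**Alternative 1:** Ring D is not bought but assembled on ring B by a cyclobutenone–ynol ether benzannulation. The cut runs through C8''–C8a'', C6''–C7'' and C4a''–C8a''. In the forward step the vinylketene released on heating 3-ethoxycyclobut-2-en-1-one A1 adds to the ring B siloxyalkyne A2. A four-electron ring opening, a six-electron ring closure and tautomerisation then give phenol A3, with the aryl group already between a free hydroxyl and a silyl ether.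
- Merits: there is no hindered cross-coupling, and the three ring D oxygens emerge differentiated (OH, silyl ether, ethyl ether) by the pericyclic course alone.
- Weak points: A2 must be made from a ring B ester by ynolate chemistry and is sensitive. A3 has no carbon on C4a'', so the whole C4''–C3''–C2'' unit and ring F are still to come, through a ring acylation that must choose C4a'' over C6''. The ethyl ether on the C5'' oxygen needs a dealkylation of its own beside the C7 methoxy group.
- Comparison: this road is better at avoiding the tri-ortho-substituted biaryl coupling. The chosen plan sets against that a one-step coupling of two available pieces, in which the iodination already provides the oxygen differentiation, and a much shorter path to ring F.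

**Alternative 2:** Ring C is closed last at C4–C4a by intramolecular Friedel–Crafts acylation. The (3S)-acid A4, a 3-aryl-3-(3,5-dimethoxyphenoxy)propanoic acid bearing the protected flavone, is activated as a mixed anhydride and acylates the symmetric phenoxy ring to give dimethoxyflavanone A5.
- Merits: either ortho carbon gives the same product, so there is no regiochemistry. The stereocentre comes from stoichiometric, predictable chemistry (carbinol formation and etherification with inversion) and does not depend on a catalytic addition with a large boronic acid. In that respect it is the safer road.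
- Weak points: the stereocentre of A4 is a benzylic aryl ether para to an oxygen. Under acylium-forming conditions it can ionise, which leads to racemisation or elimination to the cinnamic acid. The etherification at such a carbinol is itself prone to partial loss of configuration. Building A4 on the flavone-bearing arene needs about five steps from a ring B carbonyl handle. A5 then still requires one of two methyl ethers to be removed selectively with a Lewis acid on a ring-opening-prone flavanone.
- Comparison: the chosen plan creates C2 in one step from two finished halves, never exposes it to strong acid, and has no methyl ether to differentiate.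

**Alternative 3:** Ring F is made in one step by carbonylative Sonogashira annulation. Iodoresorcinol A6, a one-carbon carbonyl unit and alkyne A7 are coupled with a palladium–phosphine catalyst and an amine to form C4a''–C4'', C4''–C3'' and O1''–C2'', which gives flavone aldehyde A8.
- Merits: three bonds and the ring form in a single convergent operation, with no phosphorus waste, and only the hydroxyl ortho to the new ynone can cyclise. In step count for ring F this road is clearly better (one step against four).
- Weak points: A6 requires a phloroglucinol with one oxygen benzylated, two free, and iodine on the correct carbon, which is a differentiation problem of its own. Oxidative addition into a very electron-rich, doubly ortho-substituted iodide is slow, so non-carbonylative coupling to a benzofuran and 5-exo closure of the ynone to an aurone compete with the 6-endo path. The aldehyde of A8 then leads to the flavanone through a chalcone, whose asymmetric cyclisation is less dependable than a boronic acid addition.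
- Comparison: the chosen plan sets against the shorter ring F synthesis a closure with only one possible regiochemical and ring-size outcome, no gas handling, and a chloride handle that feeds the catalytic asymmetric formation of C2.

Key step: step 7

Assumptions:
- The C3'–C8'' axis is taken to rotate freely at room temperature in 20, which has only one substituent larger than hydrogen on the ring B side and small oxygen substituents on the ring D side, so C2 is the only stereochemical element to control.
- The sense of induction of the pyridine–oxazoline palladium catalyst on chromones is taken to parallel that on cyclic enones, which assigns the (R)-ligand to the 2S product.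

## Route

Step 1
Reactants: 1 2',4',6'-trihydroxyacetophenone
Product: 2 1-[2,4-bis(benzyloxy)-6-hydroxyphenyl]ethan-1-one
Conditions: BnBr (2.1 equiv), K2CO3, DMF, rt
Reagents that add atoms: benzyl bromide, BrCc1ccccc1
Why: Williamson ether synthesis; after two alkylations the remaining hydroxyl is locked in a hydrogen bond to the ketone and is the least nucleophilic, which leaves free exactly the oxygen that will become O1''.

Step 2
Reactants: 2 1-[2,4-bis(benzyloxy)-6-hydroxyphenyl]ethan-1-one
Product: 3 1-[4,6-bis(benzyloxy)-2-hydroxy-3-iodophenyl]ethan-1-one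
Conditions: BnMe3N ICl2, NaHCO3, CH2Cl2/MeOH, rt
Reagents that add atoms: benzyltrimethylammonium dichloroiodate, C[N+](C)(C)Cc1ccccc1.Cl[I-]Cl
Why: Electrophilic aromatic iodination; both free ring carbons are activated, but the one ortho to the free phenol has a small neighbour while the other lies between two benzyl ethers, and phenol-directed ortho iodination of 2-hydroxy-4,6-dialkoxyacetophenones with this reagent is established.

Step 3
Reactants: 3 1-[4,6-bis(benzyloxy)-2-hydroxy-3-iodophenyl]ethan-1-one; 4 [2-(benzyloxy)-5-chlorophenyl]boronic acid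
Product: 5 1-[4,6-bis(benzyloxy)-3-[2-(benzyloxy)-5-chlorophenyl]-2-hydroxyphenyl]ethan-1-one
Conditions: Pd(dppf)Cl2 (5 mol%), K2CO3, 1,4-dioxane/H2O, 90 °C
Reagents that add atoms: none
Why: Suzuki–Miyaura coupling; the C–I bond adds to zerovalent palladium far faster than the electron-rich C–Cl bond, which a ferrocenyl bisphosphine catalyst does not activate at this temperature, so the chloride is carried on as the later boron site.

Step 4
Reactants: 5 1-[4,6-bis(benzyloxy)-3-[2-(benzyloxy)-5-chlorophenyl]-2-hydroxyphenyl]ethan-1-one
Product: 7 2-bromo-1-[4,6-bis(benzyloxy)-3-[2-(benzyloxy)-5-chlorophenyl]-2-hydroxyphenyl]ethan-1-one, via bis-silylated enol ether 6 (not isolated)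
Conditions: TMSOTf (2.5 equiv), Et3N, CH2Cl2, 0 °C; then NBS, THF, −78 to 0 °C; 1 M HCl work-up
Reagents that add atoms: N-bromosuccinimide, O=C1CCC(=O)N1Br; trimethylsilyl triflate, C[Si](C)(C)OS(=O)(=O)C(F)(F)F (its silicon is present in 6 only)
Why: α-Bromination of a ketone through its silyl enol ether; the enol ether, twisted out of conjugation by two ortho substituents, is far more nucleophilic than the ring D carbon between the benzyloxy groups, so bromine goes to the methyl carbon, and the acidic work-up frees the phenol without the base that would close a benzofuranone.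

Step 5
Reactants: 7 2-bromo-1-[4,6-bis(benzyloxy)-3-[2-(benzyloxy)-5-chlorophenyl]-2-hydroxyphenyl]ethan-1-one
Product: 9 1-[4,6-bis(benzyloxy)-3-[2-(benzyloxy)-5-chlorophenyl]-2-hydroxyphenyl]-2-(triphenyl-λ5-phosphanylidene)ethan-1-one, via phosphonium bromide 8 (not isolated)
Conditions: PPh3, toluene, rt; then aq. Na2CO3, CH2Cl2
Reagents that add atoms: triphenylphosphine, c1ccc(P(c2ccccc2)c2ccccc2)cc1
Why: SN2 displacement of a primary α-keto bromide by the phosphine gives the phenacylphosphonium salt, whose CH2 is more acidic than the chelated phenol, so carbonate gives the neutral acyl-stabilised ylide with the hydroxyl still free.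

Step 6
Reactants: 9 1-[4,6-bis(benzyloxy)-3-[2-(benzyloxy)-5-chlorophenyl]-2-hydroxyphenyl]-2-(triphenyl-λ5-phosphanylidene)ethan-1-one; 10 4-(benzyloxy)benzoyl chloride
Product: 11 3,5-bis(benzyloxy)-2-[2-(benzyloxy)-5-chlorophenyl]-6-[2-(triphenyl-λ5-phosphanylidene)acetyl]phenyl 4-(benzyloxy)benzoate
Conditions: pyridine (excess), CH2Cl2, 0 °C to rt; aq. NaHCO3 wash
Reagents that add atoms: none
Why: O-Acylation of a phenol by an acid chloride through the N-acylpyridinium ion, the known first stage of flavone synthesis from 2-hydroxyphenacylidene phosphoranes; an aroyl group caught first on the ylide enolate oxygen gives an enol ester phosphonium salt that is itself an acyl donor towards the adjacent phenol, and the C8a'' hydroxyl is the only free oxygen, so the ester can only end up there.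

Step 7
Reactants: 11 3,5-bis(benzyloxy)-2-[2-(benzyloxy)-5-chlorophenyl]-6-[2-(triphenyl-λ5-phosphanylidene)acetyl]phenyl 4-(benzyloxy)benzoate
Product: 12 5,7-bis(benzyloxy)-8-[2-(benzyloxy)-5-chlorophenyl]-2-[4-(benzyloxy)phenyl]-4H-chromen-4-one
Conditions: toluene (0.02 M), 110 °C, under argon
Reagents that add atoms: none
Why: Intramolecular Wittig olefination of an ester carbonyl, the known route from ortho-acyloxyphenacylidene phosphoranes to chromones and flavones. The stabilised ylide carbon C3'' adds to the aryl ester carbonyl C2'' held ortho to it, giving a betaine and then an oxaphosphetane whose collapse expels Ph3PO and leaves the C2''=C3'' enol ether. Ring F closes in a 6-exo-trig mode, since the attacked C=O lies outside the forming six-membered ring that already contains O1''. No stereocentre is formed. The step needs attack on the ester only, which is the sole carbonyl within reach of the ylide apart from its own acyl group, and intramolecular reaction, which the ortho placement and dilution secure. Regiochemistry is fixed because only the C8a'' oxygen carries the ester while the C5'' oxygen is a benzyl ether; expulsion of the phenoxide from the betaine is reversible and leads back to the same intermediate. The medium is neutral, with no acid and no free 1,3-diketone, so no path to the 6-aryl isomer exists, and the benzyl ethers and the aryl chloride are inert.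

Step 8
Reactants: 12 5,7-bis(benzyloxy)-8-[2-(benzyloxy)-5-chlorophenyl]-2-[4-(benzyloxy)phenyl]-4H-chromen-4-one
Product: 13 5,7-bis(benzyloxy)-8-[2-(benzyloxy)-5-(4,4,5,5-tetramethyl-1,3,2-dioxaborolan-2-yl)phenyl]-2-[4-(benzyloxy)phenyl]-4H-chromen-4-one
Conditions: B2pin2, Pd2(dba)3 (2 mol%), XPhos, KOAc, 1,4-dioxane, 100 °C
Reagents that add atoms: bis(pinacolato)diboron, CC1(C)OB(OC1(C)C)B1OC(C)(C)C(C)(C)O1
Why: Miyaura borylation of an aryl chloride; the bulky dialkylbiarylphosphine now enables oxidative addition of the unhindered, electron-rich chloride that was inert in step 3, and the acetate base leaves the flavone and the benzyl ethers alone.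

Step 9
Reactants: 13 5,7-bis(benzyloxy)-8-[2-(benzyloxy)-5-(4,4,5,5-tetramethyl-1,3,2-dioxaborolan-2-yl)phenyl]-2-[4-(benzyloxy)phenyl]-4H-chromen-4-one
Product: 14 {4-(benzyloxy)-3-[5,7-bis(benzyloxy)-2-[4-(benzyloxy)phenyl]-4-oxo-4H-chromen-8-yl]phenyl}boronic acid
Conditions: NaIO4, NH4OAc, THF/acetone/H2O, rt
Reagents that add atoms: water, O
Why: Oxidative cleavage of the pinacol set free in the hydrolysis equilibrium drives the boronate to the free boronic acid, the form that transmetallates readily to cationic divalent palladium in step 12.

Step 10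
Reactants: 15 2',6'-dihydroxy-4'-methoxyacetophenone
Product: 16 1-[2-(benzyloxy)-6-hydroxy-4-methoxyphenyl]ethan-1-one
Conditions: BnBr (1.05 equiv), K2CO3, acetone, reflux
Reagents that add atoms: benzyl bromide, BrCc1ccccc1
Why: Williamson ether synthesis on a symmetric diol; after the first alkylation the second hydroxyl is held in the hydrogen bond to the ketone and resists, so the monoether is obtained.

Step 11
Reactants: 16 1-[2-(benzyloxy)-6-hydroxy-4-methoxyphenyl]ethan-1-one
Product: 18 5-(benzyloxy)-7-methoxy-4H-chromen-4-one, via enaminone 17 (not isolated)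
Conditions: Me2NCH(OMe)2, toluene, 100 °C; then conc. HCl, CH2Cl2, rt
Reagents that add atoms: N,N-dimethylformamide dimethyl acetal, COC(OC)N(C)C
Why: Enaminone formation at the methyl ketone followed by acid-promoted addition of the phenol to the β-carbon and loss of dimethylamine, the standard chromone synthesis from 2-hydroxyacetophenones.

Step 12
Reactants: 14 {4-(benzyloxy)-3-[5,7-bis(benzyloxy)-2-[4-(benzyloxy)phenyl]-4-oxo-4H-chromen-8-yl]phenyl}boronic acid; 18 5-(benzyloxy)-7-methoxy-4H-chromen-4-one (2.5 equiv)
Product: 19 (2S)-5-(benzyloxy)-2-{4-(benzyloxy)-3-[5,7-bis(benzyloxy)-2-[4-(benzyloxy)phenyl]-4-oxo-4H-chromen-8-yl]phenyl}-7-methoxy-2,3-dihydro-4H-chromen-4-one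
Conditions: Pd(OCOCF3)2 (10 mol%), (R)-4-tert-butyl-2-(pyridin-2-yl)-4,5-dihydrooxazole (12 mol%), NH4PF6, H2O (5 equiv), ClCH2CH2Cl, 60 °C
Reagents that add atoms: none
Why: Enantioselective conjugate addition of an arylboronic acid to a chromone under cationic divalent palladium with a pyridine–oxazoline ligand (transmetallation, insertion of C2=C3 into the aryl–palladium bond, protonolysis of the palladium enolate by water); C2 is set by the catalyst, the (R)-ligand being chosen to deliver the aryl group to the face that gives 2S, and the weakly acidic medium gives the flavanone no base-mediated path back to the chalcone.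

Step 13
Reactants: 19 (2S)-5-(benzyloxy)-2-{4-(benzyloxy)-3-[5,7-bis(benzyloxy)-2-[4-(benzyloxy)phenyl]-4-oxo-4H-chromen-8-yl]phenyl}-7-methoxy-2,3-dihydro-4H-chromen-4-one
Product: 20 (2S)-2-{3-[5,7-dihydroxy-2-(4-hydroxyphenyl)-4-oxo-4H-chromen-8-yl]-4-hydroxyphenyl}-5-hydroxy-7-methoxy-2,3-dihydro-4H-chromen-4-one (CNP0107492.1)
Conditions: H2 (1 atm), 10% Pd/C, THF/MeOH, rt
Reagents that add atoms: none
Why: Hydrogenolysis of five aryl benzyl ethers under neutral conditions; the aryl methyl ether, the flavone enol ether and the aryl ketones are not reduced at this pressure, and with no acid or base present C2 has no route to the chalcone.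

## Compound list

1 | 2',4',6'-trihydroxyacetophenone | CC(=O)c1c(O)cc(O)cc1O | starting material
2 | 1-[2,4-bis(benzyloxy)-6-hydroxyphenyl]ethan-1-one | CC(=O)c1c(O)cc(OCc2ccccc2)cc1OCc1ccccc1 | intermediate
3 | 1-[4,6-bis(benzyloxy)-2-hydroxy-3-iodophenyl]ethan-1-one | CC(=O)c1c(OCc2ccccc2)cc(OCc2ccccc2)c(I)c1O | intermediate
4 | [2-(benzyloxy)-5-chlorophenyl]boronic acid | OB(O)c1cc(Cl)ccc1OCc1ccccc1 | starting material
5 | 1-[4,6-bis(benzyloxy)-3-[2-(benzyloxy)-5-chlorophenyl]-2-hydroxyphenyl]ethan-1-one | CC(=O)c1c(OCc2ccccc2)cc(OCc2ccccc2)c(-c2cc(Cl)ccc2OCc2ccccc2)c1O | intermediate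
6 | {1-[4,6-bis(benzyloxy)-3-[2-(benzyloxy)-5-chlorophenyl]-2-(trimethylsilyloxy)phenyl]ethenyloxy}trimethylsilane | C=C(O[Si](C)(C)C)c1c(OCc2ccccc2)cc(OCc2ccccc2)c(-c2cc(Cl)ccc2OCc2ccccc2)c1O[Si](C)(C)C | intermediate
7 | 2-bromo-1-[4,6-bis(benzyloxy)-3-[2-(benzyloxy)-5-chlorophenyl]-2-hydroxyphenyl]ethan-1-one | O=C(CBr)c1c(OCc2ccccc2)cc(OCc2ccccc2)c(-c2cc(Cl)ccc2OCc2ccccc2)c1O | intermediate
8 | {2-[4,6-bis(benzyloxy)-3-[2-(benzyloxy)-5-chlorophenyl]-2-hydroxyphenyl]-2-oxoethyl}triphenylphosphonium bromide | O=C(C[P+](c1ccccc1)(c1ccccc1)c1ccccc1)c1c(OCc2ccccc2)cc(OCc2ccccc2)c(-c2cc(Cl)ccc2OCc2ccccc2)c1O.[Br-] | intermediate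
9 | 1-[4,6-bis(benzyloxy)-3-[2-(benzyloxy)-5-chlorophenyl]-2-hydroxyphenyl]-2-(triphenyl-λ5-phosphanylidene)ethan-1-one | O=C(C=P(c1ccccc1)(c1ccccc1)c1ccccc1)c1c(OCc2ccccc2)cc(OCc2ccccc2)c(-c2cc(Cl)ccc2OCc2ccccc2)c1O | intermediate
10 | 4-(benzyloxy)benzoyl chloride | O=C(Cl)c1ccc(OCc2ccccc2)cc1 | starting material
11 | 3,5-bis(benzyloxy)-2-[2-(benzyloxy)-5-chlorophenyl]-6-[2-(triphenyl-λ5-phosphanylidene)acetyl]phenyl 4-(benzyloxy)benzoate | O=C(C=P(c1ccccc1)(c1ccccc1)c1ccccc1)c1c(OCc2ccccc2)cc(OCc2ccccc2)c(-c2cc(Cl)ccc2OCc2ccccc2)c1OC(=O)c1ccc(OCc2ccccc2)cc1 | intermediate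
12 | 5,7-bis(benzyloxy)-8-[2-(benzyloxy)-5-chlorophenyl]-2-[4-(benzyloxy)phenyl]-4H-chromen-4-one | O=c1cc(-c2ccc(OCc3ccccc3)cc2)oc2c(-c3cc(Cl)ccc3OCc3ccccc3)c(OCc3ccccc3)cc(OCc3ccccc3)c12 | intermediate
13 | 5,7-bis(benzyloxy)-8-[2-(benzyloxy)-5-(4,4,5,5-tetramethyl-1,3,2-dioxaborolan-2-yl)phenyl]-2-[4-(benzyloxy)phenyl]-4H-chromen-4-one | O=c1cc(-c2ccc(OCc3ccccc3)cc2)oc2c(-c3cc(B4OC(C)(C)C(C)(C)O4)ccc3OCc3ccccc3)c(OCc3ccccc3)cc(OCc3ccccc3)c12 | intermediate
14 | {4-(benzyloxy)-3-[5,7-bis(benzyloxy)-2-[4-(benzyloxy)phenyl]-4-oxo-4H-chromen-8-yl]phenyl}boronic acid | O=c1cc(-c2ccc(OCc3ccccc3)cc2)oc2c(-c3cc(B(O)O)ccc3OCc3ccccc3)c(OCc3ccccc3)cc(OCc3ccccc3)c12 | intermediate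
15 | 2',6'-dihydroxy-4'-methoxyacetophenone | COc1cc(O)c(C(C)=O)c(O)c1 | starting material
16 | 1-[2-(benzyloxy)-6-hydroxy-4-methoxyphenyl]ethan-1-one | COc1cc(O)c(C(C)=O)c(OCc2ccccc2)c1 | intermediate
17 | (E)-1-[2-(benzyloxy)-6-hydroxy-4-methoxyphenyl]-3-(dimethylamino)prop-2-en-1-one | COc1cc(O)c(C(=O)/C=C/N(C)C)c(OCc2ccccc2)c1 | intermediate
18 | 5-(benzyloxy)-7-methoxy-4H-chromen-4-one | COc1cc(OCc2ccccc2)c2c(=O)ccoc2c1 | intermediate
19 | (2S)-5-(benzyloxy)-2-{4-(benzyloxy)-3-[5,7-bis(benzyloxy)-2-[4-(benzyloxy)phenyl]-4-oxo-4H-chromen-8-yl]phenyl}-7-methoxy-2,3-dihydro-4H-chromen-4-one | COc1cc(OCc2ccccc2)c2c(c1)O[C@H](c1ccc(OCc3ccccc3)c(-c3c(OCc4ccccc4)cc(OCc4ccccc4)c4c(=O)cc(-c5ccc(OCc6ccccc6)cc5)oc34)c1)CC2=O | intermediate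
20 | (2S)-2-{3-[5,7-dihydroxy-2-(4-hydroxyphenyl)-4-oxo-4H-chromen-8-yl]-4-hydroxyphenyl}-5-hydroxy-7-methoxy-2,3-dihydro-4H-chromen-4-one | COc1cc(O)c2c(c1)O[C@H](c1ccc(O)c(-c3c(O)cc(O)c4c(=O)cc(-c5ccc(O)cc5)oc34)c1)CC2=O | target

## Step count and risk

Total: 13 steps. Longest linear sequence: 11 steps (steps 1 to 9, 12 and 13). The chromone branch (steps 10 and 11) joins at step 12.

**Step 7 (key step).** The ester is flanked by the ortho aryl group and is twisted, so ring closure may be slow. Prolonged heating then favours irreversible transfer of the aroyl group from oxygen to the ylide carbon, or ester cleavage by traces of water.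
Fallback: sets out from 5 and returns at 12. Claisen–Schmidt condensation of 5 with commercial 4-(benzyloxy)benzaldehyde (KOH, EtOH/THF) gives the 2'-hydroxychalcone F1. Oxidative cyclisation with catalytic I2 in DMSO at about 120 °C then closes ring F onto the only free phenol, which gives 12. The C5'' oxygen stays etherified, so no second phenol can compete.

**Step 4.** Electrophilic bromination may go partly to the ring D carbon between the two benzyloxy groups, or enol silane formation at the doubly ortho-substituted ketone may be incomplete. Any contact of the bromoketone with base leads to closure of a benzofuranone.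
Fallback: sets out from 5 and returns at 7, with no electrophilic bromine. Detrifluoroacetylative diazo transfer starts with LiHMDS and 2,2,2-trifluoroethyl trifluoroacetate, which give the trifluoroacetyl ketone F2. Methanesulfonyl azide and Et3N convert F2 into the α-diazoketone F3. Aqueous HBr in ether at 0 °C then converts F3 into 7 with loss of nitrogen.

**Step 6.** The aroyl group may be taken up at the ylide carbon and not at the hindered, hydrogen-bonded phenol. The resulting diacyl ylide cannot undergo the closure.
Fallback: sets out from 5 and returns at 11; the ester is made before phosphorus is introduced. Acid chloride 10 with Et3N and DMAP acylates 5 to the aryl ester F4. Soft enolisation (TMSOTf, Et3N) gives the silyl enol ether F5 without a free enolate that could migrate the acyl group. NBS then gives the bromoacetyl ester F6, PPh3 gives the phosphonium bromide F7, and aqueous NaHCO3 releases 11.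

**Step 12.** Insertion into the electron-rich 5,7-dialkoxychromone may be slow, so protodeboronation and homocoupling consume the valuable acid 14. Facial selectivity may erode with the electron-rich aryl group. Competing addition to the flavone C2''=C3'' of a second molecule is disfavoured by its aryl substituent and by the excess of 18.
Fallback: sets out from 13 and 18 and returns at 19, making step 9 unnecessary. The aryl group is delivered from monovalent rhodium: [Rh(OH)(cod)]2 with an electron-poor atropisomeric bisphosphine, using the enantiomer that gives 2S, in aqueous toluene at room temperature. This is the other established catalytic manifold for flavanones from chromones. It runs through an aryl–rhodium insertion and a rhodium enolate and accepts the boronate directly.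

**Step 13.** Over-reduction is possible (hydrogenolysis of the benzylic C2–O1 bond to a dihydrochalcone, or saturation of C2''=C3''). The hindered C7'' benzyl ether may be cleaved incompletely as partly deprotected material precipitates.
Fallback: sets out from 19 and returns at 20. Lewis-acid debenzylation with BCl3 and pentamethylbenzene as cation scavenger in CH2Cl2 at −78 °C is used. It spares the C7 methyl ether, which is not peri to a carbonyl, and involves no hydrogen.

## Further compounds

F1 | step 7 | (E)-1-[4,6-bis(benzyloxy)-3-[2-(benzyloxy)-5-chlorophenyl]-2-hydroxyphenyl]-3-[4-(benzyloxy)phenyl]prop-2-en-1-one | O=C(/C=C/c1ccc(OCc2ccccc2)cc1)c1c(OCc2ccccc2)cc(OCc2ccccc2)c(-c2cc(Cl)ccc2OCc2ccccc2)c1O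
F2 | step 4 | 1-[4,6-bis(benzyloxy)-3-[2-(benzyloxy)-5-chlorophenyl]-2-hydroxyphenyl]-4,4,4-trifluorobutane-1,3-dione | O=C(CC(=O)C(F)(F)F)c1c(OCc2ccccc2)cc(OCc2ccccc2)c(-c2cc(Cl)ccc2OCc2ccccc2)c1O
F3 | step 4 | 2-diazo-1-[4,6-bis(benzyloxy)-3-[2-(benzyloxy)-5-chlorophenyl]-2-hydroxyphenyl]ethan-1-one | [N-]=[N+]=CC(=O)c1c(OCc2ccccc2)cc(OCc2ccccc2)c(-c2cc(Cl)ccc2OCc2ccccc2)c1O
F4 | step 6 | 2-acetyl-3,5-bis(benzyloxy)-6-[2-(benzyloxy)-5-chlorophenyl]phenyl 4-(benzyloxy)benzoate | CC(=O)c1c(OCc2ccccc2)cc(OCc2ccccc2)c(-c2cc(Cl)ccc2OCc2ccccc2)c1OC(=O)c1ccc(OCc2ccccc2)cc1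
F5 | step 6 | 3,5-bis(benzyloxy)-2-[2-(benzyloxy)-5-chlorophenyl]-6-[1-(trimethylsilyloxy)ethenyl]phenyl 4-(benzyloxy)benzoate | C=C(O[Si](C)(C)C)c1c(OCc2ccccc2)cc(OCc2ccccc2)c(-c2cc(Cl)ccc2OCc2ccccc2)c1OC(=O)c1ccc(OCc2ccccc2)cc1
F6 | step 6 | 3,5-bis(benzyloxy)-2-[2-(benzyloxy)-5-chlorophenyl]-6-(2-bromoacetyl)phenyl 4-(benzyloxy)benzoate | O=C(CBr)c1c(OCc2ccccc2)cc(OCc2ccccc2)c(-c2cc(Cl)ccc2OCc2ccccc2)c1OC(=O)c1ccc(OCc2ccccc2)cc1
F7 | step 6 | {2-[4,6-bis(benzyloxy)-3-[2-(benzyloxy)-5-chlorophenyl]-2-[4-(benzyloxy)benzoyloxy]phenyl]-2-oxoethyl}triphenylphosphonium bromide | O=C(C[P+](c1ccccc1)(c1ccccc1)c1ccccc1)c1c(OCc2ccccc2)cc(OCc2ccccc2)c(-c2cc(Cl)ccc2OCc2ccccc2)c1OC(=O)c1ccc(OCc2ccccc2)cc1.[Br-]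
F0 | step 12 | none | none
F0 | step 13 | none | none
A1 | alternative 1 | 3-ethoxycyclobut-2-en-1-one | CCOC1=CC(=O)C1
A2 | alternative 1 | {[2-(benzyloxy)-5-chlorophenyl]ethynyloxy}tri(propan-2-yl)silane | CC(C)[Si](OC#Cc1cc(Cl)ccc1OCc1ccccc1)(C(C)C)C(C)C
A3 | alternative 1 | 2-[2-(benzyloxy)-5-chlorophenyl]-5-ethoxy-3-(triisopropylsilyloxy)phenol | CCOc1cc(O)c(-c2cc(Cl)ccc2OCc2ccccc2)c(O[Si](C(C)C)(C(C)C)C(C)C)c1
A4 | alternative 2 | (3S)-3-{4-(benzyloxy)-3-[5,7-bis(benzyloxy)-2-[4-(benzyloxy)phenyl]-4-oxo-4H-chromen-8-yl]phenyl}-3-(3,5-dimethoxyphenoxy)propanoic acid | COc1cc(OC)cc(O[C@@H](CC(=O)O)c2ccc(OCc3ccccc3)c(-c3c(OCc4ccccc4)cc(OCc4ccccc4)c4c(=O)cc(-c5ccc(OCc6ccccc6)cc5)oc34)c2)c1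
A5 | alternative 2 | (2S)-2-{4-(benzyloxy)-3-[5,7-bis(benzyloxy)-2-[4-(benzyloxy)phenyl]-4-oxo-4H-chromen-8-yl]phenyl}-5,7-dimethoxy-2,3-dihydro-4H-chromen-4-one | COc1cc(OC)c2c(c1)O[C@H](c1ccc(OCc3ccccc3)c(-c3c(OCc4ccccc4)cc(OCc4ccccc4)c4c(=O)cc(-c5ccc(OCc6ccccc6)cc5)oc34)c1)CC2=O
A6 | alternative 3 | 4-(benzyloxy)-3-[4-(benzyloxy)-2,6-dihydroxy-3-iodophenyl]benzaldehyde | O=Cc1ccc(OCc2ccccc2)c(-c2c(O)cc(OCc3ccccc3)c(I)c2O)c1
A7 | alternative 3 | 1-(benzyloxy)-4-ethynylbenzene | C#Cc1ccc(OCc2ccccc2)cc1
A8 | alternative 3 | 4-(benzyloxy)-3-{5-(benzyloxy)-2-[4-(benzyloxy)phenyl]-7-hydroxy-4-oxo-4H-chromen-8-yl}benzaldehyde | O=Cc1ccc(OCc2ccccc2)c(-c2c(O)cc(OCc3ccccc3)c3c(=O)cc(-c4ccc(OCc5ccccc5)cc4)oc23)c1
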